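## Retrosynthetic overview
1. The last operation is acid removal of four MOM ethers and one TBS ether from the protected flavanone. Rings A and B are bought as arenes (phloroglucinol, methyl 2,4-dihydroxybenzoate), and ring C is the only ring built and is formed last.
2. The key disconnection is C3–C4 of ring C, made by an enantioselective rhodium-catalysed intramolecular hydroacylation (6-endo) of a 2-(1-arylvinyloxy)benzaldehyde. This open isomer of the protected flavanone has no C2 stereocentre, and one step gives ring C, the C4 ketone and (2S).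
3. Enabling feature: in ring C, C2 carries both O1 and ring B, C3 is an unsubstituted CH2, and C4 sits on C4a, ortho to the O1-bearing C8a of ring A. C2–C3 therefore maps onto a 1,1-disubstituted enol ether that O1 holds next to a formyl group.
4. The enol ether aldehyde comes from an ortho-iodophenol of ring A and 2,4-bis(methoxymethoxy)benzoic acid by esterification at O1, Petasis methylenation, and iodine–lithium exchange with formylation.
5. For ring A and the side chain, lithiated tris-MOM phloroglucinol opens a trans-3-prenyl-4-methylbutyrolactone (a temporary ring); the (S)-methyl lactone and an anti alkylation set both side-chain centres. Chelation-controlled loss of one MOM group frees O1, an ortho-quinone methide reduction turns the ketone into the C8 benzylic CH2, and ortho-iodination marks C4a.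

Key step: step 14

Assumption: (S)-4-methyldihydrofuran-2(3H)-one is taken as a catalogue compound, and because the sense of induction of DTBM-SEGPHOS on an O-vinyl substrate cannot be read from precedent, the ligand enantiomer that leads to the 2S series is assigned by closing a model aldehyde, both enantiomers being equally available.

## Route

Step 1
Reactants: 1 phloroglucinol
Product: 2 1,3,5-tris(methoxymethoxy)benzene
Conditions: NaH, MOMCl, DMF, 0 °C to rt
Reagents that add atoms: chloromethyl methyl ether (MOMCl), COCCl
Why: Williamson-type O-alkylation of the three equivalent phenoxides gives the tris-acetal, whose MOM groups later direct the lithiation, allow one chelation-controlled removal and all fall in the final acid step.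

Step 2
Reactants: 3 (S)-4-methyldihydrofuran-2(3H)-one, 4 prenyl bromide
Product: 6 (3S,4S)-4-methyl-3-(3-methylbut-2-en-1-yl)dihydrofuran-2(3H)-one, via lithium enolate 5 (not isolated)
Conditions: LiN(iPr)2, THF, −78 °C; then 4, DMPU, −78 to −40 °C
Reagents that add atoms: none
Why: Lactone enolate alkylation (SN2 on an allylic bromide): the bromide approaches the flat enolate 5 on the face anti to the C4 methyl group, so the new C3 centre should come out trans to it, that is (3S,4S), which maps onto the (2R) and (2S) side-chain centres of the target.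

Step 3
Reactants: 2 1,3,5-tris(methoxymethoxy)benzene, 6 (3S,4S)-4-methyl-3-(3-methylbut-2-en-1-yl)dihydrofuran-2(3H)-one
Product: 8 (2S,3S)-4-hydroxy-3-methyl-2-(3-methylbut-2-en-1-yl)-1-[2,4,6-tris(methoxymethoxy)phenyl]butan-1-one, via aryllithium 7 (not isolated)
Conditions: 2, n-BuLi, THF, 0 °C; then 6, −78 °C; aq NH4Cl at −78 °C
Reagents that add atoms: none
Why: Directed ortho-lithiation between two MOM ethers (the three ring C–H positions are equivalent) followed by nucleophilic acyl substitution on the lactone; the crowded lithium hemiketal should survive until the cold quench, which blocks a second addition and keeps the centre next to the new ketone from epimerising.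

Step 4
Reactants: 8 (2S,3S)-4-hydroxy-3-methyl-2-(3-methylbut-2-en-1-yl)-1-[2,4,6-tris(methoxymethoxy)phenyl]butan-1-one
Product: 9 (2S,3S)-4-(tert-butyldimethylsilyloxy)-3-methyl-2-(3-methylbut-2-en-1-yl)-1-[2,4,6-tris(methoxymethoxy)phenyl]butan-1-one
Conditions: TBSCl, imidazole, CH2Cl2, rt
Reagents that add atoms: tert-butyldimethylsilyl chloride (TBSCl), CC(C)(C)[Si](C)(C)Cl
Why: Standard silylation of the only free hydroxyl group traps the open hydroxy ketone form and masks the alcohol against the later acylation, titanium and organolithium steps.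

Step 5
Reactants: 9 (2S,3S)-4-(tert-butyldimethylsilyloxy)-3-methyl-2-(3-methylbut-2-en-1-yl)-1-[2,4,6-tris(methoxymethoxy)phenyl]butan-1-one
Product: 10 (2S,3S)-4-(tert-butyldimethylsilyloxy)-1-[2-hydroxy-4,6-bis(methoxymethoxy)phenyl]-3-methyl-2-(3-methylbut-2-en-1-yl)butan-1-one
Conditions: MgBr2·OEt2, CH2Cl2/Et2O, 0 °C to rt; then H2O
Reagents that add atoms: none
Why: Chelation-controlled Lewis acid cleavage of an aryl MOM ether: MgBr2 bridges the ketone oxygen and one of the two equivalent ortho acetal oxygens, so only an ortho MOM group is lost, and the hydroxyl group set free next to the side chain is the future O1.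

Step 6
Reactants: 10 (2S,3S)-4-(tert-butyldimethylsilyloxy)-1-[2-hydroxy-4,6-bis(methoxymethoxy)phenyl]-3-methyl-2-(3-methylbut-2-en-1-yl)butan-1-one
Product: 11 methyl carbonate of 10 at the phenolic oxygen (side-chain centres 2S,3S unchanged)
Conditions: ClCO2Me, Et3N, DMAP (cat.), THF, 0 °C
Reagents that add atoms: methyl chloroformate, COC(=O)Cl
Why: O-acylation of the hydrogen-bonded phenol to the mixed carbonate arms the ketone for ortho-hydroxyl-assisted deoxygenation.

Step 7
Reactants: 11 methyl carbonate of 10
Product: 13 2-[(2R)-2-[(2S)-1-(tert-butyldimethylsilyloxy)propan-2-yl]-5-methylhex-4-en-1-yl]-3,5-bis(methoxymethoxy)phenol, via ortho-quinone methide 12 (not isolated)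
Conditions: NaBH4, THF/H2O, 0 °C to rt
Reagents that add atoms: none
Why: Ortho-hydroxyl-assisted deoxygenation of a phenone: hydride reduces the ketone, the carbonate migrates to the benzylic alkoxide and is expelled to give ortho-quinone methide 12, and a second hydride adds in conjugate fashion to the methide carbon, all under basic conditions in which the neighbouring stereocentre is not touched.

Step 8
Reactants: 13 2-[(2R)-2-[(2S)-1-(tert-butyldimethylsilyloxy)propan-2-yl]-5-methylhex-4-en-1-yl]-3,5-bis(methoxymethoxy)phenol
Product: 14 2-[(2R)-2-[(2S)-1-(tert-butyldimethylsilyloxy)propan-2-yl]-5-methylhex-4-en-1-yl]-6-iodo-3,5-bis(methoxymethoxy)phenol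
Conditions: NIS (1.0 equiv), CH2Cl2, −78 to −20 °C, dark
Reagents that add atoms: N-iodosuccinimide (NIS), O=C1CCC(=O)N1I
Why: Electrophilic aromatic iodination of a very electron-rich phenol: the position ortho to the free hydroxyl group (flanked by OH and one OMOM) is less crowded than the one between two OMOM groups, and at low temperature the ring should outrun the trisubstituted alkene.

Step 9
Reactants: 15 methyl 2,4-dihydroxybenzoate
Product: 16 methyl 2,4-bis(methoxymethoxy)benzoate
Conditions: NaH, MOMCl, DMF, 0 °C to rt
Reagents that add atoms: chloromethyl methyl ether (MOMCl), COCCl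
Why: Williamson-type O-alkylation, in which NaH is needed to break the hydrogen bond of the 2-OH to the ester.

Step 10
Reactants: 16 methyl 2,4-bis(methoxymethoxy)benzoate
Product: 17 2,4-bis(methoxymethoxy)benzoic acid
Conditions: LiOH, THF/MeOH/H2O, 45 °C; then 1 M HCl to pH 4, 0 °C
Reagents that add atoms: lithium hydroxide, [Li+].[OH-]
Why: Ester saponification under conditions to which aryl MOM ethers are inert, followed by a cold and mild acidification.

Step 11
Reactants: 14 2-[(2R)-2-[(2S)-1-(tert-butyldimethylsilyloxy)propan-2-yl]-5-methylhex-4-en-1-yl]-6-iodo-3,5-bis(methoxymethoxy)phenol, 17 2,4-bis(methoxymethoxy)benzoic acid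
Product: 18 aryl ester of 14 (through its phenolic oxygen) with acid 17
Conditions: DCC, DMAP (cat.), CH2Cl2, rt
Reagents that add atoms: none
Why: Steglich esterification (carbodiimide activation, acyl transfer by DMAP) works on hindered phenols and avoids an acid chloride that would endanger the MOM groups.

Step 12
Reactants: 18 aryl ester of 14 with acid 17
Product: 19 1-[2,4-bis(methoxymethoxy)phenyl]ethenyl ether of iodophenol 14 (ester C=O replaced by C=CH2)
Conditions: Cp2TiMe2, toluene, 70 °C, dark; chromatography on Et3N-deactivated silica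
Reagents that add atoms: Cp2TiMe2, C[Ti](C)(C1C=CC=C1)C1C=CC=C1
Why: Petasis methylenation: thermally formed Cp2Ti=CH2 converts the aryl ester carbonyl through an oxatitanacyclobutane into the 1-arylvinyl aryl ether under non-acidic conditions that spare the aryl iodide, the acetals, the silyl ether and the trisubstituted alkene.

Step 13
Reactants: 19 1-[2,4-bis(methoxymethoxy)phenyl]ethenyl ether of iodophenol 14
Product: 21 2-{1-[2,4-bis(methoxymethoxy)phenyl]ethenyloxy}-3-[(2R)-2-[(2S)-1-(tert-butyldimethylsilyloxy)propan-2-yl]-5-methylhex-4-en-1-yl]-4,6-bis(methoxymethoxy)benzaldehyde, via aryllithium 20 (not isolated)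
Conditions: n-BuLi, THF, −78 °C; DMF, −78 to 0 °C; then H2O
Reagents that add atoms: N,N-dimethylformamide (DMF), CN(C)C=O
Why: Iodine–lithium exchange, much faster at −78 °C than any MOM-directed deprotonation, followed by formylation of aryllithium 20 with DMF places the aldehyde carbon (future C4) between O1 and the future 5-OMOM group, and the basic medium protects the enol ether.

Step 14
Reactants: 21 2-{1-[2,4-bis(methoxymethoxy)phenyl]ethenyloxy}-3-[(2R)-2-[(2S)-1-(tert-butyldimethylsilyloxy)propan-2-yl]-5-methylhex-4-en-1-yl]-4,6-bis(methoxymethoxy)benzaldehyde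
Product: 22 (2S)-2-[2,4-bis(methoxymethoxy)phenyl]-8-[(2R)-2-[(2S)-1-(tert-butyldimethylsilyloxy)propan-2-yl]-5-methylhex-4-en-1-yl]-5,7-bis(methoxymethoxy)chroman-4-one
Conditions: [Rh(cod)Cl]2 (2.5 mol %), DTBM-SEGPHOS (5 mol %, enantiomer chosen for (2S)-22), NaB[3,5-(CF3)2C6H3]4 (5 mol %), 4 Å molecular sieves, THF, 60 °C
Reagents that add atoms: none
Why: Proposed new method: oxidative addition of the formyl C–H bond of 21 to the cationic monovalent rhodium bisphosphine complex gives an acyl rhodium hydride in which O1 holds the 1,1-disubstituted enol ether on the metal; hydride insertion puts H on C2 and rhodium on the terminal carbon C3, and C–C reductive elimination from the seven-membered rhodacycle forms C3–C4, so that ring C, the C4 ketone and C2 arise in one redox-neutral isomerisation. The closest known reaction type is the rhodium/DTBM-SEGPHOS-catalysed, endo-selective, enantioselective hydroacylation of ortho-allylbenzaldehydes with 1,1-disubstituted alkenes to 3-substituted 1-tetralones (the carbocyclic counterpart of ring C), supported by the same reaction of N-vinylindole-2-carbaldehydes, where the alkene also carries the heteroatom; an O-vinyl substrate closing a chromanone has not been shown. Ring C closes in the 6-endo-trig mode with respect to the alkene. The new stereocentre C2 is set in the hydride insertion, where the axially chiral bisphosphine chooses the face of the enol ether (reagent control), the side-chain stereocentres being too remote to interfere. The step needs 6-endo over 5-exo regioselectivity, secured by the 1,1-disubstitution (the 5-exo path requires a tertiary benzylic alkyl rhodium species and a quaternary centre), chemoselectivity over the trisubstituted side-chain alkene, secured by its distance and substitution, and insertion faster than decarbonylation, favoured by chelation through O1 and the alkene. The neutral medium leaves the acid-labile enol ether of 21 and the base-labile C2–O1 bond of 22 intact.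

Step 15
Reactants: 22 (2S)-2-[2,4-bis(methoxymethoxy)phenyl]-8-[(2R)-2-[(2S)-1-(tert-butyldimethylsilyloxy)propan-2-yl]-5-methylhex-4-en-1-yl]-5,7-bis(methoxymethoxy)chroman-4-one
Product: 23 (2S)-2-(2,4-dihydroxyphenyl)-5,7-dihydroxy-8-[(2R)-2-[(2S)-1-hydroxypropan-2-yl]-5-methylhex-4-en-1-yl]chroman-4-one (target, CNP0262638.1)
Conditions: 2 M aq HCl, THF/i-PrOH, 40 °C
Reagents that add atoms: none
Why: Acid hydrolysis of the four aryl MOM acetals and the primary silyl ether in one operation; dilute acid at mild temperature is chosen because base would open ring C through the 4'-phenoxide and scramble C2, while the isolated trisubstituted alkene has no phenol within reach for cyclisation.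

## Compound list
1 | phloroglucinol (benzene-1,3,5-triol) | Oc1cc(O)cc(O)c1 | starting material
2 | 1,3,5-tris(methoxymethoxy)benzene | COCOc1cc(OCOC)cc(OCOC)c1 | intermediate
3 | (S)-4-methyldihydrofuran-2(3H)-one | O=C1C[C@H](C)CO1 | starting material
4 | prenyl bromide (1-bromo-3-methylbut-2-ene) | CC(C)=CCBr | starting material
5 | lithium enolate of 3 (4S) | [Li]OC1=C[C@H](C)CO1 | intermediate
6 | (3S,4S)-4-methyl-3-(3-methylbut-2-en-1-yl)dihydrofuran-2(3H)-one (trans) | CC(C)=CC[C@H](C(=O)O1)[C@H](C)C1 | intermediate
7 | 2,4,6-tris(methoxymethoxy)phenyllithium | [Li]c1c(OCOC)cc(OCOC)cc1OCOC | intermediate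
8 | (2S,3S)-4-hydroxy-3-methyl-2-(3-methylbut-2-en-1-yl)-1-[2,4,6-tris(methoxymethoxy)phenyl]butan-1-one | CC(C)=CC[C@H](C(=O)c1c(OCOC)cc(OCOC)cc1OCOC)[C@H](C)CO | intermediate
9 | TBS ether of 8 (2S,3S) | CC(C)=CC[C@H](C(=O)c1c(OCOC)cc(OCOC)cc1OCOC)[C@H](C)CO[Si](C)(C)C(C)(C)C | intermediate
10 | (2S,3S)-4-(tert-butyldimethylsilyloxy)-1-[2-hydroxy-4,6-bis(methoxymethoxy)phenyl]-3-methyl-2-(3-methylbut-2-en-1-yl)butan-1-one | CC(C)=CC[C@H](C(=O)c1c(OCOC)cc(OCOC)cc1O)[C@H](C)CO[Si](C)(C)C(C)(C)C | intermediate
11 | aryl methyl carbonate of 10 | CC(C)=CC[C@H](C(=O)c1c(OCOC)cc(OCOC)cc1OC(=O)OC)[C@H](C)CO[Si](C)(C)C(C)(C)C | intermediate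
12 | ortho-quinone methide (6-alkylidene-3,5-bis(methoxymethoxy)cyclohexa-2,4-dienone, side-chain centres as in 11) | CC(C)=CC[C@H](C=C1C(=O)C=C(OCOC)C=C1OCOC)[C@H](C)CO[Si](C)(C)C(C)(C)C | intermediate
13 | 2-[(2R)-2-[(2S)-1-(tert-butyldimethylsilyloxy)propan-2-yl]-5-methylhex-4-en-1-yl]-3,5-bis(methoxymethoxy)phenol | CC(C)=CC[C@H](Cc1c(OCOC)cc(OCOC)cc1O)[C@H](C)CO[Si](C)(C)C(C)(C)C | intermediate
14 | 6-iodo derivative of 13 (iodine ortho to OH) | CC(C)=CC[C@H](Cc1c(OCOC)cc(OCOC)c(I)c1O)[C@H](C)CO[Si](C)(C)C(C)(C)C | intermediate
15 | methyl 2,4-dihydroxybenzoate | COC(=O)c1ccc(O)cc1O | starting material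
16 | methyl 2,4-bis(methoxymethoxy)benzoate | COC(=O)c1ccc(OCOC)cc1OCOC | intermediate
17 | 2,4-bis(methoxymethoxy)benzoic acid | OC(=O)c1ccc(OCOC)cc1OCOC | intermediate
18 | 2,4-bis(methoxymethoxy)benzoate ester of iodophenol 14 | CC(C)=CC[C@H](Cc1c(OCOC)cc(OCOC)c(I)c1OC(=O)c1ccc(OCOC)cc1OCOC)[C@H](C)CO[Si](C)(C)C(C)(C)C | intermediate
19 | 1-[2,4-bis(methoxymethoxy)phenyl]ethenyl ether of iodophenol 14 | CC(C)=CC[C@H](Cc1c(OCOC)cc(OCOC)c(I)c1OC(=C)c1ccc(OCOC)cc1OCOC)[C@H](C)CO[Si](C)(C)C(C)(C)C | intermediate
20 | aryllithium from 19 (Li in place of I) | CC(C)=CC[C@H](Cc1c(OCOC)cc(OCOC)c([Li])c1OC(=C)c1ccc(OCOC)cc1OCOC)[C@H](C)CO[Si](C)(C)C(C)(C)C | intermediate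
21 | 2-{1-[2,4-bis(methoxymethoxy)phenyl]ethenyloxy}-3-[(2R)-2-[(2S)-1-(tert-butyldimethylsilyloxy)propan-2-yl]-5-methylhex-4-en-1-yl]-4,6-bis(methoxymethoxy)benzaldehyde | CC(C)=CC[C@H](Cc1c(OCOC)cc(OCOC)c(C=O)c1OC(=C)c1ccc(OCOC)cc1OCOC)[C@H](C)CO[Si](C)(C)C(C)(C)C | intermediate
22 | (2S)-2-[2,4-bis(methoxymethoxy)phenyl]-8-[(2R)-2-[(2S)-1-(tert-butyldimethylsilyloxy)propan-2-yl]-5-methylhex-4-en-1-yl]-5,7-bis(methoxymethoxy)chroman-4-one | CC(C)=CC[C@H](Cc1c(OCOC)cc(OCOC)c2c1O[C@H](c1ccc(OCOC)cc1OCOC)CC2=O)[C@H](C)CO[Si](C)(C)C(C)(C)C | intermediate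
23 | (2S)-2-(2,4-dihydroxyphenyl)-5,7-dihydroxy-8-[(2R)-2-[(2S)-1-hydroxypropan-2-yl]-5-methylhex-4-en-1-yl]chroman-4-one | CC(C)=CC[C@H](Cc1c(O)cc(O)c2c1O[C@H](c1ccc(O)cc1O)CC2=O)[C@H](C)CO | target

## Step count and risks
Total step count: 15.
Longest linear sequence: 12 steps (1, 3 to 8, 11 to 15; the branch that starts with step 2 is equally long).

**1. Step 14.**
- What may go wrong:
  - decarbonylation of the acyl rhodium hydride;
  - β-aryloxide elimination from the alkyl rhodium species;
  - Prins-type attack of the enol ether on the aldehyde, or hydrolysis of the enol ether, caused by the Lewis-acidic cationic metal;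
  - insufficient facial selectivity in the hydride insertion.
- Fallback, from 21 back to 22: a thiol-catalysed radical-chain hydroacylation (acyl radical cyclisation under polarity-reversal catalysis) with tert-dodecanethiol and 1,1'-azobis(cyclohexanecarbonitrile) in toluene at 100 °C.
  - The thiyl radical abstracts the formyl hydrogen, and the aroyl radical adds 6-endo to the CH2 terminus to give the benzylic, oxygen-stabilised C2 radical. The thiol then returns a hydrogen atom.
  - The C3–C4 bond and ring C form in the same way, but without control at C2, so 22 should come with the (2R)-epimer of 22 F1.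
  - The two are diastereomers because of the side chain and are separated by preparative HPLC.
  - F1 is opened with KOH in MeOH to the 2'-hydroxychalcone F2, which re-closes with NaOAc in hot EtOH (oxa-Michael addition) to the same pair for another separation.

**2. Step 3.**
- What may go wrong: the hindered aryllithium may deprotonate the α-branched lactone instead of adding to it. Material would be lost and the centre next to the carbonyl group would epimerise.
- Fallback, from 6 (and 7) back to 9: the electrophile is changed from an ester to an aldehyde.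
  - i-Bu2AlH in CH2Cl2 at −78 °C reduces 6 to the lactol F3.
  - Two equivalents of 7 add to the open hydroxy aldehyde form of F3 and give the benzylic diol F4, whose carbinol epimers are of no consequence.
  - TBSCl and imidazole silylate only the primary hydroxyl group, to the mono-TBS diol F5.
  - Dess–Martin periodinane buffered with NaHCO3 oxidises the benzylic carbinol to ketone 9.

**3. Step 8.**
- What may go wrong:
  - iodination at the position between the two MOM ethers;
  - double iodination;
  - attack of the iodonium source on the side-chain alkene.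
- Fallback, from 13 back to 14: the site is fixed by directed ortho-metalation instead of electrophilic substitution.
  - NaH and ClC(O)NEt2 convert 13 into the O-aryl diethylcarbamate F6.
  - s-BuLi/TMEDA in THF at −78 °C metalates the only free position next to the carbamate, where the carbamate is the strongest director and is reinforced by the adjacent OMOM. I2 then gives the iodo carbamate F7.
  - Reductive cleavage of the carbamate with Cp2Zr(H)Cl in THF at rt returns iodophenol 14 without touching the aryl iodide, the acetals or the silyl ether.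

## Further compounds
F1 | step 14 | (2R)-epimer of 22 | CC(C)=CC[C@H](Cc1c(OCOC)cc(OCOC)c2c1O[C@@H](c1ccc(OCOC)cc1OCOC)CC2=O)[C@H](C)CO[Si](C)(C)C(C)(C)C
F2 | step 14 | (E)-2'-hydroxychalcone from ring opening of F1 or 22 | CC(C)=CC[C@H](Cc1c(OCOC)cc(OCOC)c(C(=O)/C=C/c2ccc(OCOC)cc2OCOC)c1O)[C@H](C)CO[Si](C)(C)C(C)(C)C
F3 | step 3 | (3S,4S)-4-methyl-3-(3-methylbut-2-en-1-yl)tetrahydrofuran-2-ol (lactol, anomers) | CC(C)=CC[C@H](C(O)O1)[C@H](C)C1
F4 | step 3 | (2S,3S)-3-methyl-2-(3-methylbut-2-en-1-yl)-1-[2,4,6-tris(methoxymethoxy)phenyl]butane-1,4-diol (C1 epimers) | CC(C)=CC[C@H](C(O)c1c(OCOC)cc(OCOC)cc1OCOC)[C@H](C)CO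
F5 | step 3 | 4-O-TBS ether of F4 | CC(C)=CC[C@H](C(O)c1c(OCOC)cc(OCOC)cc1OCOC)[C@H](C)CO[Si](C)(C)C(C)(C)C
F6 | step 8 | O-aryl N,N-diethylcarbamate of 13 | CC(C)=CC[C@H](Cc1c(OCOC)cc(OCOC)cc1OC(=O)N(CC)CC)[C@H](C)CO[Si](C)(C)C(C)(C)C
F7 | step 8 | O-aryl N,N-diethylcarbamate of 14 (iodine ortho to the carbamate) | CC(C)=CC[C@H](Cc1c(OCOC)cc(OCOC)c(I)c1OC(=O)N(CC)CC)[C@H](C)CO[Si](C)(C)C(C)(C)C
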